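Everything rests on disconnecting the O–C4' bond of the 8-O-4' ether. The feature exploited is that C4' of ring B carries the C8 oxygen between the two methoxy-bearing carbons C3' and C5': this 1,2,3-trioxygenated pattern maps onto a 2-alkoxycyclohexane-1,3-dione. In one operation a rhodium carbenoid, generated from a cyclic 2-diazo-1,3-dione that carries a ring ester as latent allyl group, inserts into the free C8 hydroxyl and forms the hindered ether bond without breaking the C8–O bond. The alcohol partner is the erythro (7R,8S) diol from L-lactate, silylated at the benzylic C7 oxygen. Aromatisation and O-methylation then turn the dione into ring B.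

Key step: step 8

Numbering and shorthand: C7 is the carbinol carbon on ring A (the 3,4-dimethoxyphenyl ring), C8 the methine carrying the ether oxygen and the C9 methyl, ring B the allyl-bearing ring; R*O denotes the [(1R,2S)-1-[(tert-butyldimethylsilyl)oxy]-1-(3,4-dimethoxyphenyl)propan-2-yl]oxy group.

Assumption: 12 is drawn as the diketone although it should exist mainly as its enol, and the enolisable ring centres of 12 to 16 are left unassigned because they vanish at 17.

Step 1
Reactants: 1 ethyl (S)-2-hydroxypropanoate (ethyl L-lactate)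
Product: 2 ethyl (S)-2-(benzyloxy)propanoate
Conditions: BnOC(=NH)CCl3, TfOH (cat.), cyclohexane/CH2Cl2, rt
Reagents that add atoms: benzyl 2,2,2-trichloroacetimidate, ClC(Cl)(Cl)C(=N)OCc1ccccc1
Why: Acid-catalysed benzylation with the trichloroacetimidate (imidate O-alkylation) etherifies the hydroxyl without base, so the α-centre is never enolised and stays (S).

Step 2
Reactants: 2 ethyl (S)-2-(benzyloxy)propanoate
Product: 3 (S)-2-(benzyloxy)-N-methoxy-N-methylpropanamide
Conditions: MeNH(OMe)·HCl, iPrMgCl, THF, −20 → 0 °C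
Reagents that add atoms: N,O-dimethylhydroxylamine hydrochloride, CNOC.Cl
Why: The chloromagnesium amide formed from the hydrochloride and iPrMgCl acylates on the ester (Weinreb amide formation by magnesium amide aminolysis) at a temperature too low for epimerisation of the α-alkoxy centre.

Step 3
Reactants: 3 (S)-2-(benzyloxy)-N-methoxy-N-methylpropanamide; 4 4-bromo-1,2-dimethoxybenzene (4-bromoveratrole)
Product: 6 (S)-2-(benzyloxy)-1-(3,4-dimethoxyphenyl)propan-1-one, via arylmagnesium bromide 5 (not isolated)
Conditions: 4, Mg, THF, reflux → rt; then 3, THF, 0 °C; aq NH4Cl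
Reagents that add atoms: none
Why: In this Weinreb ketone synthesis the aryl Grignard reagent adds only once because the chelated tetrahedral magnesium adduct survives until the cold NH4Cl quench, which also keeps the enolisable α-benzyloxy ketone from racemising.

Step 4
Reactants: 6 (S)-2-(benzyloxy)-1-(3,4-dimethoxyphenyl)propan-1-one
Product: 7 (1R,2S)-2-(benzyloxy)-1-(3,4-dimethoxyphenyl)propan-1-ol
Conditions: Zn(BH4)2, Et2O, −30 → 0 °C; aq NH4Cl
Reagents that add atoms: none
Why: Chelation-controlled hydride reduction (Cram chelate model): zinc bridges the carbonyl and benzyloxy oxygens and hydride enters from the face of the C8 hydrogen, away from the C9 methyl, which sets C7 as (R) and so should give the erythro alcohol.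

Step 5
Reactants: 7 (1R,2S)-2-(benzyloxy)-1-(3,4-dimethoxyphenyl)propan-1-ol
Product: 8 {[(1R,2S)-2-(benzyloxy)-1-(3,4-dimethoxyphenyl)propyl]oxy}(tert-butyl)dimethylsilane
Conditions: TBSOTf, 2,6-lutidine, CH2Cl2, 0 °C
Reagents that add atoms: tert-butyldimethylsilyl trifluoromethanesulfonate, CC(C)(C)[Si](C)(C)OS(=O)(=O)C(F)(F)F
Why: Silylation of the secondary benzylic alcohol with the silyl triflate and a hindered base is fast at 0 °C and touches neither stereocentre.

Step 6
Reactants: 8 {[(1R,2S)-2-(benzyloxy)-1-(3,4-dimethoxyphenyl)propyl]oxy}(tert-butyl)dimethylsilane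
Product: 9 (1R,2S)-1-[(tert-butyldimethylsilyl)oxy]-1-(3,4-dimethoxyphenyl)propan-2-ol
Conditions: H2 (1 atm), Pd/C (10% palladium on carbon), EtOAc, rt
Reagents that add atoms: none
Why: Catalytic hydrogenolysis cleaves the primary benzyl ether much faster than the silylated secondary benzylic C7–O bond, and the neutral aprotic medium gives the silyl group no chance to migrate to the freed C8 hydroxyl.

Step 7
Reactants: 10 ethyl 3,5-dioxocyclohexane-1-carboxylate
Product: 11 ethyl 4-diazo-3,5-dioxocyclohexane-1-carboxylate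
Conditions: 4-acetamidobenzenesulfonyl azide, Et3N, MeCN, 0 °C → rt
Reagents that add atoms: 4-acetamidobenzenesulfonyl azide, CC(=O)Nc1ccc(cc1)S(=O)(=O)N=[N+]=[N-]
Why: Regitz diazo transfer from the sulfonyl azide to the triethylammonium enolate of the 1,3-dione occurs only at the doubly activated C4 methylene.

Step 8
Reactants: 9 (1R,2S)-1-[(tert-butyldimethylsilyl)oxy]-1-(3,4-dimethoxyphenyl)propan-2-ol; 11 ethyl 4-diazo-3,5-dioxocyclohexane-1-carboxylate
Product: 12 ethyl 4-(R*O)-3,5-dioxocyclohexane-1-carboxylate
Conditions: Rh2(OAc)4 (2 mol%), PhF, 80 °C; 11 (2 equiv) added slowly by syringe pump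
Reagents that add atoms: none
Why: Rh2(OAc)4 expels N2 from 11 to give an electrophilic rhodium carbenoid at the carbon between the two carbonyls, the free C8 hydroxyl of 9 adds to it, and proton transfer in the oxonium ylide releases the 2-alkoxy-1,3-dione 12, so the O–C4' bond forms while the C8–O bond is never broken. This is a rhodium carbenoid O–H insertion, a known reaction of cyclic 2-diazo-1,3-diones with alcohols. No ring is closed, ring B being delivered preformed as the dione. No configured stereocentre is created, since the ring centres of 12 are enolisable and vanish on aromatisation, while C7 (R) and C8 (S) are only carried through. The step needs chemoselectivity for O–H insertion over Wolff ring contraction, attack on the electron-rich ring A, attack on the silyl ether oxygen and carbene dimerisation. Catalysis well below the thermal Wolff temperature, the hydroxyl being the only protic and the most nucleophilic site of 9, the bulk of the silyl group around the C7 oxygen and slow addition of 11 should secure it; an ester, not an alkene, sits on the dione so that no cyclopropanation can compete.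

Step 9
Reactants: 12 ethyl 4-(R*O)-3,5-dioxocyclohexane-1-carboxylate
Product: 13 ethyl 4-(R*O)-3-methoxy-5-oxocyclohex-3-ene-1-carboxylate
Conditions: TMSCHN2, PhMe/MeOH, 0 °C → rt
Reagents that add atoms: trimethylsilyldiazomethane, C[Si](C)(C)C=[N+]=[N-]
Why: The acidic enol of 12 is O-methylated by the diazomethane surrogate under neutral conditions (diazoalkane etherification), C-methylation being excluded at the fully substituted C4, and both enol oxygens give the same constitution.

Step 10
Reactants: 13 ethyl 4-(R*O)-3-methoxy-5-oxocyclohex-3-ene-1-carboxylate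
Product: 17 ethyl 3-hydroxy-5-methoxy-4-(R*O)benzoate, via selenide 14 (not isolated), via selenoxide 15 (not isolated), via cyclohexadienone 16 (not isolated)
Conditions: LDA (LiN(iPr)2), THF, −78 °C; PhSeBr, −78 °C; then H2O2 (30%), pyridine, CH2Cl2, 0 °C → rt
Reagents that add atoms: none
Why: Selenoxide elimination: the kinetic lithium enolate is selenenylated, oxidation gives the selenoxide, syn-elimination gives the cross-conjugated dienone and this tautomerises to the phenol, every enolate regiochemistry converging on 17, while base and low temperature spare the benzylic C7 silyl ether of ring A, which quinone oxidants or acidic halogen-based aromatisations would attack.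

Step 11
Reactants: 17 ethyl 3-hydroxy-5-methoxy-4-(R*O)benzoate
Product: 18 ethyl 3,5-dimethoxy-4-(R*O)benzoate
Conditions: MeI, K2CO3, acetone, 50 °C
Reagents that add atoms: iodomethane, CI
Why: Williamson etherification of the potassium phenoxide with iodomethane installs the second methoxy group of ring B.

Step 12
Reactants: 18 ethyl 3,5-dimethoxy-4-(R*O)benzoate
Product: 19 [3,5-dimethoxy-4-(R*O)phenyl]methanol
Conditions: LiAlH4, THF, 0 °C; Fieser work-up
Reagents that add atoms: none
Why: Hydride reduction of the benzoate ester with LiAlH4 gives the primary benzylic alcohol, and silyl and aryl ethers are inert to it at 0 °C.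

Step 13
Reactants: 19 [3,5-dimethoxy-4-(R*O)phenyl]methanol
Product: 20 5-(bromomethyl)-1,3-dimethoxy-2-(R*O)benzene
Conditions: CBr4, PPh3, CH2Cl2, 0 °C; used crude
Reagents that add atoms: tetrabromomethane, BrC(Br)(Br)Br
Why: The Appel reaction converts the primary benzylic alcohol into the bromide under neutral conditions that generate no HBr, so the benzylic silyl ether at C7 is kept.

Step 14
Reactants: 20 5-(bromomethyl)-1,3-dimethoxy-2-(R*O)benzene
Product: 21 5-allyl-1,3-dimethoxy-2-(R*O)benzene
Conditions: CH2=CHMgBr, CuI (10 mol%), THF, −20 → 0 °C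
Reagents that add atoms: vinylmagnesium bromide, C=C[Mg]Br
Why: Copper-catalysed cross-coupling of a benzylic bromide with a vinyl Grignard reagent (Kumada-type substitution through a vinylcuprate) forms the ArCH2–CH=CH2 bond at low temperature, where the allyl group does not move into conjugation.

Step 15
Reactants: 21 5-allyl-1,3-dimethoxy-2-(R*O)benzene
Product: 22 (1R,2S)-2-(4-allyl-2,6-dimethoxyphenoxy)-1-(3,4-dimethoxyphenyl)propan-1-ol
Conditions: Bu4NF (TBAF), THF, 0 °C → rt
Reagents that add atoms: none
Why: Fluoride cleaves the Si–O bond (desilylation driven by the strong Si–F bond) without affecting the C7 or C8 configuration, the aryl ether or the allyl group.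

Compound list
1 | ethyl (S)-2-hydroxypropanoate (ethyl L-lactate) | CCOC(=O)[C@H](C)O | starting material
2 | ethyl (S)-2-(benzyloxy)propanoate | CCOC(=O)[C@H](C)OCc1ccccc1 | intermediate
3 | (S)-2-(benzyloxy)-N-methoxy-N-methylpropanamide | CON(C)C(=O)[C@H](C)OCc1ccccc1 | intermediate
4 | 4-bromo-1,2-dimethoxybenzene (4-bromoveratrole) | COc1ccc(Br)cc1OC | starting material
5 | 3,4-dimethoxyphenylmagnesium bromide (not isolated) | COc1ccc([Mg]Br)cc1OC | intermediate
6 | (S)-2-(benzyloxy)-1-(3,4-dimethoxyphenyl)propan-1-one | COc1ccc(cc1OC)C(=O)[C@H](C)OCc2ccccc2 | intermediate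
7 | (1R,2S)-2-(benzyloxy)-1-(3,4-dimethoxyphenyl)propan-1-ol | c1ccccc1CO[C@@H](C)[C@H](O)c2ccc(OC)c(OC)c2 | intermediate
8 | {[(1R,2S)-2-(benzyloxy)-1-(3,4-dimethoxyphenyl)propyl]oxy}(tert-butyl)dimethylsilane | c1ccccc1CO[C@@H](C)[C@H](O[Si](C)(C)C(C)(C)C)c2ccc(OC)c(OC)c2 | intermediate
9 | (1R,2S)-1-[(tert-butyldimethylsilyl)oxy]-1-(3,4-dimethoxyphenyl)propan-2-ol | O[C@@H](C)[C@H](O[Si](C)(C)C(C)(C)C)c1ccc(OC)c(OC)c1 | intermediate
10 | ethyl 3,5-dioxocyclohexane-1-carboxylate | CCOC(=O)C1CC(=O)CC(=O)C1 | starting material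
11 | ethyl 4-diazo-3,5-dioxocyclohexane-1-carboxylate | CCOC(=O)C1CC(=O)C(=[N+]=[N-])C(=O)C1 | intermediate
12 | ethyl 4-{[(1R,2S)-1-[(tert-butyldimethylsilyl)oxy]-1-(3,4-dimethoxyphenyl)propan-2-yl]oxy}-3,5-dioxocyclohexane-1-carboxylate | CCOC(=O)C1CC(=O)C(O[C@@H](C)[C@H](O[Si](C)(C)C(C)(C)C)c2ccc(OC)c(OC)c2)C(=O)C1 | intermediate
13 | ethyl 4-(R*O)-3-methoxy-5-oxocyclohex-3-ene-1-carboxylate (both ring epimers) | CCOC(=O)C1CC(=O)C(O[C@@H](C)[C@H](O[Si](C)(C)C(C)(C)C)c2ccc(OC)c(OC)c2)=C(OC)C1 | intermediate
14 | ethyl 4-(R*O)-5-methoxy-3-oxo-2-(phenylselanyl)cyclohex-4-ene-1-carboxylate (not isolated) | CCOC(=O)C1CC(OC)=C(O[C@@H](C)[C@H](O[Si](C)(C)C(C)(C)C)c2ccc(OC)c(OC)c2)C(=O)C1[Se]c3ccccc3 | intermediate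
15 | ethyl 4-(R*O)-5-methoxy-3-oxo-2-(phenylseleninyl)cyclohex-4-ene-1-carboxylate (not isolated) | CCOC(=O)C1CC(OC)=C(O[C@@H](C)[C@H](O[Si](C)(C)C(C)(C)C)c2ccc(OC)c(OC)c2)C(=O)C1[Se](=O)c3ccccc3 | intermediate
16 | ethyl 4-(R*O)-5-methoxy-3-oxocyclohexa-1,4-diene-1-carboxylate (not isolated) | CCOC(=O)C1=CC(=O)C(O[C@@H](C)[C@H](O[Si](C)(C)C(C)(C)C)c2ccc(OC)c(OC)c2)=C(OC)C1 | intermediate
17 | ethyl 3-hydroxy-5-methoxy-4-(R*O)benzoate | CCOC(=O)c1cc(O)c(O[C@@H](C)[C@H](O[Si](C)(C)C(C)(C)C)c2ccc(OC)c(OC)c2)c(OC)c1 | intermediate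
18 | ethyl 3,5-dimethoxy-4-(R*O)benzoate | CCOC(=O)c1cc(OC)c(O[C@@H](C)[C@H](O[Si](C)(C)C(C)(C)C)c2ccc(OC)c(OC)c2)c(OC)c1 | intermediate
19 | [3,5-dimethoxy-4-(R*O)phenyl]methanol | OCc1cc(OC)c(O[C@@H](C)[C@H](O[Si](C)(C)C(C)(C)C)c2ccc(OC)c(OC)c2)c(OC)c1 | intermediate
20 | 5-(bromomethyl)-1,3-dimethoxy-2-(R*O)benzene | BrCc1cc(OC)c(O[C@@H](C)[C@H](O[Si](C)(C)C(C)(C)C)c2ccc(OC)c(OC)c2)c(OC)c1 | intermediate
21 | 5-allyl-1,3-dimethoxy-2-(R*O)benzene (silyl ether of the target) | C=CCc1cc(OC)c(O[C@@H](C)[C@H](O[Si](C)(C)C(C)(C)C)c2ccc(OC)c(OC)c2)c(OC)c1 | intermediate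
22 | (1R,2S)-2-(4-allyl-2,6-dimethoxyphenoxy)-1-(3,4-dimethoxyphenyl)propan-1-ol | C=CCc1cc(OC)c(O[C@@H](C)[C@H](O)c2ccc(OC)c(OC)c2)c(OC)c1 | target

Total step count: 15.
Longest linear sequence: 14 steps (steps 1 to 6, then 8 to 15, from ethyl L-lactate 1); step 7 is the one-step side branch.

Steps most likely to fail

Step 8. The carbenoid may be lost to dimerisation, to the enol hydroxyl of the product or to the ring A arene before the hindered C8 hydroxyl captures it, so that conversion of 9 stalls. The fallback makes the O–C4' bond by SN2 inversion with a phenol; it sets out from 4-bromo-1,2-dimethoxybenzene 4 (as its Grignard reagent 5) and comes back at the target 22. Purchased 4-allyl-2,6-dimethoxyphenol F1 and purchased methyl (R)-lactate F2 are joined under Mitsunobu conditions (PPh3, DIAD, THF), which inverts the lactate centre and should give methyl (S)-2-(4-allyl-2,6-dimethoxyphenoxy)propanoate F3. MeNH(OMe)·HCl with iPrMgCl should convert this into the Weinreb amide F4, and addition of 5 should give the aryl ketone F5. Reduction with Zn(BH4)2, again under chelation control, should favour the erythro alcohol 22, with chromatographic removal of any threo isomer.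

Step 10. Enolisation may be incomplete or unselective, more than one selenium may be introduced, or the new electron-rich phenol may be oxidised further by the peroxide and selenium species. The fallback is a Saegusa–Ito oxidation that sets out from 13 and comes back at 17. Compound 13 is converted with LDA and TMSCl into the silyl dienol ether F6, which is treated with Pd(OAc)2 in MeCN. β-Hydride elimination from the palladium enolate should give dienone 16, which tautomerises to 17 with no peroxide present.

Step 14. The very electron-rich benzylic bromide may ionise, or undergo halogen–magnesium exchange and Wurtz-type homocoupling, faster than it is substituted. The fallback reverses the polarity; it sets out from 19 and comes back at 21. Alcohol 19 is converted (MsCl, Et3N, LiCl) into the more stable benzylic chloride F7, and zinc dust with LiCl in THF should give the benzylzinc chloride F8. A Negishi coupling of F8 with vinyl bromide and Pd(PPh3)4 should then give 21.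

Further compounds
F1 | step 8 | 4-allyl-2,6-dimethoxyphenol (purchased) | C=CCc1cc(OC)c(O)c(OC)c1
F2 | step 8 | methyl (R)-2-hydroxypropanoate (methyl (R)-lactate, purchased) | COC(=O)[C@@H](C)O
F3 | step 8 | methyl (S)-2-(4-allyl-2,6-dimethoxyphenoxy)propanoate | COC(=O)[C@H](C)Oc1c(OC)cc(CC=C)cc1OC
F4 | step 8 | (S)-2-(4-allyl-2,6-dimethoxyphenoxy)-N-methoxy-N-methylpropanamide | CON(C)C(=O)[C@H](C)Oc1c(OC)cc(CC=C)cc1OC
F5 | step 8 | (S)-2-(4-allyl-2,6-dimethoxyphenoxy)-1-(3,4-dimethoxyphenyl)propan-1-one | COc1ccc(cc1OC)C(=O)[C@H](C)Oc2c(OC)cc(CC=C)cc2OC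
F6 | step 10 | ethyl 4-(R*O)-3-methoxy-5-[(trimethylsilyl)oxy]cyclohexa-3,5-diene-1-carboxylate | CCOC(=O)C1CC(OC)=C(O[C@@H](C)[C@H](O[Si](C)(C)C(C)(C)C)c2ccc(OC)c(OC)c2)C(O[Si](C)(C)C)=C1
F7 | step 14 | 5-(chloromethyl)-1,3-dimethoxy-2-(R*O)benzene | ClCc1cc(OC)c(O[C@@H](C)[C@H](O[Si](C)(C)C(C)(C)C)c2ccc(OC)c(OC)c2)c(OC)c1
F8 | step 14 | [3,5-dimethoxy-4-(R*O)benzyl]zinc chloride | Cl[Zn]Cc1cc(OC)c(O[C@@H](C)[C@H](O[Si](C)(C)C(C)(C)C)c2ccc(OC)c(OC)c2)c(OC)c1
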